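**Retrosynthetic overview**
- The last events are epoxidation of the ring C3=C4 alkene, acylation of C1–OH, and a double Mitsunobu that inverts C2 and C8 while installing two angelates.
- Key disconnection C6–C7: a C7 vinyl radical from a 2-bromoallylic epoxy alcohol adds to the free diene terminus of unprotected (1R,2S)-toluene cis-dihydrodiol, anti to C1–OH; hydrogen transfer at C5 restores C3=C4.
- The diene diol comes from 4-iodotoluene by dioxygenase cis-dihydroxylation (iodine steers the enantiomeric sense) and hydrogenolysis of the C–I bond.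
- The side-chain fragment comes from 2-bromoacrolein and allylMgBr (Brown allylation sets C8), cross-metathesis to the prenyl unit, and Shi epoxidation (sets C10).
- Ring order: the carbocycle is the dearomatised arene (first), the side-chain oxirane is made on the fragment (second), the ring oxirane is made last.

**Assumptions:** bisabolane locants are used throughout (ring C1–C6: C1 and C2 carry the oxygens, C3 the methyl, C6 the side chain; side chain C7(=C14H2)–C8–C9–C10–C11). 2-Bromoacrolein and a toluene-dioxygenase strain are taken as obtainable.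

**Step 1**
Reactants: 1 4-iodotoluene
Product: 2 (1S,2S)-3-iodo-6-methylcyclohexa-3,5-diene-1,2-diol
Conditions: Pseudomonas putida UV4 whole cells (toluene dioxygenase), glucose, air, pH 7.2 phosphate buffer, 30 °C; EtOAc extraction, recrystallisation
Reagents that add atoms: dioxygen, O=O
Why: Enzymatic arene cis-dihydroxylation (toluene dioxygenase) in which the iodine, larger than methyl, fixes the binding orientation, so both carbinol centres (1S,2S) are set by the enzyme on the two carbons lying between I and CH3.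

**Step 2**
Reactants: 2 (1S,2S)-3-iodo-6-methylcyclohexa-3,5-diene-1,2-diol
Product: 3 (1R,2S)-3-methylcyclohexa-3,5-diene-1,2-diol
Conditions: H2 (1 atm), Pd/C (10% Pd), NaOAc, MeOH, 20 °C, stopped at 1 equiv H2
Reagents that add atoms: none
Why: Chemoselective catalytic hydrogenolysis of the vinylic C–I bond (fast oxidative addition to zerovalent palladium, with iodide moderating the catalyst toward the diene) removes the directing group and leaves the otherwise inaccessible enantiomer of toluene cis-dihydrodiol with no stereocentre touched.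

**Step 3**
Reactants: 4 allylmagnesium bromide; 5 2-bromoacrolein
Product: 8 (3R)-2-bromohexa-1,5-dien-3-ol, via B-allyldiisopinocampheylborane 6 (not isolated), via O-diisopinocampheylboryl ether 7 (not isolated)
Conditions: (+)-Ipc2BOMe [from (−)-α-pinene], Et2O, 0 °C; then 5, −78 °C; NaOH, H2O2, 0 °C
Reagents that add atoms: none
Why: Brown asymmetric allylboration through a chair Zimmerman–Traxler transition state, in which the (−)-α-pinene-derived isopinocampheyl groups deliver allyl to the Re face of the aldehyde and set C8 as R (the configuration needed before the later inversion).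

**Step 4**
Reactants: 8 (3R)-2-bromohexa-1,5-dien-3-ol; 9 2-methylbut-2-ene
Product: 10 (3R)-2-bromo-6-methylhepta-1,5-dien-3-ol
Conditions: second-generation Grubbs catalyst RuCl2(H2IMes)(PCy3)(=CHPh) (3 mol%), 9 (excess), CH2Cl2, 35 °C
Reagents that add atoms: none
Why: Olefin cross-metathesis converts the terminal vinyl group into the prenyl terminus while the hindered, electron-poor 2-bromo-1-alkene does not engage the ruthenium carbene and C8 is untouched.

**Step 5**
Reactants: 10 (3R)-2-bromo-6-methylhepta-1,5-dien-3-ol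
Product: 11 (2R)-3-bromo-1-[(2R)-3,3-dimethyloxiran-2-yl]but-3-en-2-ol
Conditions: D-fructose-derived Shi ketone (0.3 equiv), KHSO5 (as 2KHSO5·KHSO4·K2SO4), K2CO3, Bu4NHSO4, Na2B4O7/Na2(EDTA) buffer, MeCN–CH2(OMe)2–H2O, 0 °C
Reagents that add atoms: potassium peroxymonosulfate, [K+].[O-]S(=O)(=O)OO
Why: Shi asymmetric epoxidation, whose spiro transition state with the D-fructose-derived dioxirane gives the R oxirane at C10 of the trisubstituted alkene by reagent control, while the bromoalkene is too electron-poor to react.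

**Step 6**
Reactants: 3 (1R,2S)-3-methylcyclohexa-3,5-diene-1,2-diol; 11 (2R)-3-bromo-1-[(2R)-3,3-dimethyloxiran-2-yl]but-3-en-2-ol
Product: 12 (1R,2S,6R)-6-{(3R)-4-[(2R)-3,3-dimethyloxiran-2-yl]-3-hydroxybut-1-en-2-yl}-3-methylcyclohex-3-ene-1,2-diol
Conditions: 3 (3 equiv), Bu3SnH (1.3 equiv, syringe pump, 6 h), Et3B (0.3 equiv)/air, t-BuOH–PhH 1:1, 25 °C
Reagents that add atoms: none
Why: Proposed new method: Bu3Sn• abstracts bromine from 11 to give the σ-vinyl radical at C7, which adds (about 10^8 M−1 s−1, faster than its reduction at the low stannane concentration) to the unsubstituted diene terminus C6 of 3 on the face anti to the adjacent C1–OH, setting C6 as R (side chain trans to C1–O), and the resulting C5–C4–C3 allyl radical takes hydrogen from Bu3SnH at the less hindered C5 to restore the trisubstituted C3=C4 alkene; the closest known reaction types are Stork-type tin-hydride vinyl-radical additions to alkenes and the anti-selective additions to arene cis-dihydrodiol dienes.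

**Step 7**
Reactants: 12 (1R,2S,6R)-6-{(3R)-4-[(2R)-3,3-dimethyloxiran-2-yl]-3-hydroxybut-1-en-2-yl}-3-methylcyclohex-3-ene-1,2-diol; 13 angelic acid [(Z)-2-methylbut-2-enoic acid]
Product: 14 (1R,5R,6R)-5-{(3S)-4-[(2R)-3,3-dimethyloxiran-2-yl]-3-[(Z)-2-methylbut-2-enoyloxy]but-1-en-2-yl}-6-hydroxy-2-methylcyclohex-2-en-1-yl (Z)-2-methylbut-2-enoate
Conditions: 13 (3 equiv), PPh3 (3 equiv), DIAD (3 equiv), THF, 0 → 20 °C
Reagents that add atoms: none
Why: Double Mitsunobu esterification, in which the two activated allylic carbinols C2 and C8 are displaced by angelate with SN2 inversion (C2–O becomes trans to C1–O, C8 becomes S) while the non-allylic, flanked C1–OH is left, and the absence of acyl chloride or nucleophilic amine catalyst keeps the Z geometry of the acid.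

**Step 8**
Reactants: 14 the C2,C8-bis-angelate with free C1–OH; 13 angelic acid
Product: 16 (1R,2R,6R)-6-{(3S)-4-[(2R)-3,3-dimethyloxiran-2-yl]-3-[(Z)-2-methylbut-2-enoyloxy]but-1-en-2-yl}-3-methylcyclohex-3-ene-1,2-diyl bis[(Z)-2-methylbut-2-enoate], via angelic 2,4,6-trichlorobenzoic anhydride 15 (not isolated)
Conditions: 13, 2,4,6-Cl3C6H2COCl, Et3N, PhMe, 20 °C; then 14, 80 °C
Reagents that add atoms: none
Why: Yamaguchi-type mixed-anhydride esterification run without DMAP acylates the hindered C1–OH with retention and without Z-to-E isomerisation of the angelate, the alcohol attacking the less hindered angeloyl carbonyl.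

**Step 9**
Reactants: 16 the tri-angelate diene
Product: 17 target, (1S,2S,3R,4R,6S)-4-{(3S)-4-[(2R)-3,3-dimethyloxiran-2-yl]-3-[(Z)-2-methylbut-2-enoyloxy]but-1-en-2-yl}-1-methyl-7-oxabicyclo[4.1.0]heptane-2,3-diyl bis[(Z)-2-methylbut-2-enoate]
Conditions: L-fructose-derived (enantiomeric) Shi ketone (0.3 equiv), KHSO5 (as 2KHSO5·KHSO4·K2SO4), K2CO3, Bu4NHSO4, Na2B4O7/Na2(EDTA) buffer, MeCN–CH2(OMe)2–H2O, 0 °C
Reagents that add atoms: potassium peroxymonosulfate, [K+].[O-]S(=O)(=O)OO
Why: Shi asymmetric epoxidation with the enantiomeric ketone delivers oxygen to the ring C3=C4 alkene on the face anti to the C2 angelate and the C6 side chain (catalyst preference and substrate bias should agree), setting C3 and C4, while the angelate double bonds and the 1,1-disubstituted alkene are too electron-poor or hindered to compete.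

**Compound list**
1 | 4-iodotoluene | Cc1ccc(I)cc1 | starting material
2 | (1S,2S)-3-iodo-6-methylcyclohexa-3,5-diene-1,2-diol | CC1=CC=C(I)[C@@H](O)[C@H]1O | intermediate
3 | (1R,2S)-3-methylcyclohexa-3,5-diene-1,2-diol | CC1=CC=C[C@@H](O)[C@H]1O | intermediate
4 | allylmagnesium bromide | C=CC[Mg]Br | starting material
5 | 2-bromoacrolein | C=C(Br)C=O | starting material
6 | B-allyldiisopinocampheylborane [(−)-α-pinene series] | C=CCB([C@H]1C[C@H]2C[C@@H]([C@@H]1C)C2(C)C)[C@H]1C[C@H]2C[C@@H]([C@@H]1C)C2(C)C | intermediate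
7 | (3R)-2-bromohexa-1,5-dien-3-yl diisopinocampheylborinate | C=C(Br)[C@@H](CC=C)OB([C@H]1C[C@H]2C[C@@H]([C@@H]1C)C2(C)C)[C@H]1C[C@H]2C[C@@H]([C@@H]1C)C2(C)C | intermediate
8 | (3R)-2-bromohexa-1,5-dien-3-ol | C=C(Br)[C@@H](CC=C)O | intermediate
9 | 2-methylbut-2-ene | CC=C(C)C | starting material
10 | (3R)-2-bromo-6-methylhepta-1,5-dien-3-ol | C=C(Br)[C@@H](CC=C(C)C)O | intermediate
11 | (2R)-3-bromo-1-[(2R)-3,3-dimethyloxiran-2-yl]but-3-en-2-ol | C=C(Br)[C@@H](C[C@H]1OC1(C)C)O | intermediate
12 | (1R,2S,6R)-6-{(3R)-4-[(2R)-3,3-dimethyloxiran-2-yl]-3-hydroxybut-1-en-2-yl}-3-methylcyclohex-3-ene-1,2-diol | C=C([C@@H](C[C@H]1OC1(C)C)O)[C@H]1CC=C(C)[C@H](O)[C@@H]1O | intermediate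
13 | angelic acid, (Z)-2-methylbut-2-enoic acid | C/C=C(/C)C(=O)O | starting material
14 | C2,C8-bis-angelate with free C1–OH (name as in step 7) | C=C([C@H](C[C@H]1OC1(C)C)OC(=O)/C(C)=C\C)[C@H]1CC=C(C)[C@@H](OC(=O)/C(C)=C\C)[C@@H]1O | intermediate
15 | angelic 2,4,6-trichlorobenzoic anhydride | C/C=C(/C)C(=O)OC(=O)c1c(Cl)cc(Cl)cc1Cl | intermediate
16 | C1,C2,C8-tri-angelate diene (name as in step 8) | C=C([C@H](C[C@H]1OC1(C)C)OC(=O)/C(C)=C\C)[C@H]1CC=C(C)[C@@H](OC(=O)/C(C)=C\C)[C@@H]1OC(=O)/C(C)=C\C | intermediate
17 | CNP0258231.1 (name as in step 9) | C=C([C@H](C[C@H]1OC1(C)C)OC(=O)/C(C)=C\C)[C@H]1C[C@@H]2O[C@]2(C)[C@@H](OC(=O)/C(C)=C\C)[C@@H]1OC(=O)/C(C)=C\C | target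

**Totals**
Total step count: 9.
Longest linear sequence: 7 steps (3, 4, 5, 6, 7, 8, 9) from 2-bromoacrolein and allylmagnesium bromide; the arene branch (steps 1 and 2) joins at step 6.

**Steps most likely to fail, with fallbacks**

Step 6 (intermolecular vinyl-radical addition to the unprotected diene diol). The risks are direct reduction of 11, attack syn to C1–OH, and hydrogen delivery at C3 instead of C5. The fallback moves the radical to the ring. It sets out from 3: silylation (TBSOTf, 2,6-lutidine, CH2Cl2) gives the bis-TBS ether F1. Copper-catalysed protoboration (CuCl, Xantphos, KOt-Bu, B2pin2, MeOH, THF) puts boron on C6 and hydrogen on C5 to give the homoallylic pinacol boronate F2. F2 is coupled with 11 under dual photoredox/nickel catalysis (Ir[dF(CF3)ppy]2(dtbbpy)PF6, NiCl2(dme), dtbbpy, DMAP as Lewis-base activator, blue LED), where the C6 radical is captured by the vinyl-nickel species anti to the C1 silyloxy group, to give the coupled bis-TBS ether F3. Bu4NF in THF then returns the route to triol 12.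

Step 7 (double Mitsunobu with a weak acid on a triol). The risks are SN2′ esters, intramolecular ether formation from C1–OH onto C8, and incomplete reaction at the hindered C2. The fallback sets out from 12: Mitsunobu with the more acidic chloroacetic acid (PPh3, DIAD, THF) gives the C2,C8-bis(chloroacetate) F4. Mild methanolysis (K2CO3, MeOH, 0 °C) gives the C2,C8-inverted triol F5. All three hydroxyls are then acylated in one operation with the angelic/2,4,6-trichlorobenzoic mixed anhydride (Et3N, PhMe, 80 °C), rejoining the route at tri-angelate 16.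

Step 9 (face and site selectivity of the last epoxidation). The risks are the wrong-face epoxide and attack on the 1,1-disubstituted alkene. The fallback installs the ring oxirane one step earlier under hydroxyl direction. It sets out from 14, which still has the free C1–OH on the required face: VO(acac)2 and t-BuOOH in PhMe let the homoallylic hydroxyl deliver oxygen syn to itself across C3=C4, giving the epoxy alcohol F6. F6 is then angeloylated under the conditions of step 8 and arrives at target 17.

**Further compounds**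
F1 | step 6 | (1R,2S)-3-methyl-1,2-bis(tert-butyldimethylsilyloxy)cyclohexa-3,5-diene | CC1=CC=C[C@@H](O[Si](C)(C)C(C)(C)C)[C@H]1O[Si](C)(C)C(C)(C)C
F2 | step 6 | C6 pinacol boronate of the bis-TBS ether (boron on C6, hydrogen on C5, C3=C4 retained) | CC1(C)OB(OC1(C)C)[C@H]1CC=C(C)[C@H](O[Si](C)(C)C(C)(C)C)[C@@H]1O[Si](C)(C)C(C)(C)C
F3 | step 6 | C1,C2-bis-TBS ether of 12 | C=C([C@@H](C[C@H]1OC1(C)C)O)[C@H]1CC=C(C)[C@H](O[Si](C)(C)C(C)(C)C)[C@@H]1O[Si](C)(C)C(C)(C)C
F4 | step 7 | C2,C8-bis(chloroacetate) with inverted C2 and C8 and free C1–OH | C=C([C@H](C[C@H]1OC1(C)C)OC(=O)CCl)[C@H]1CC=C(C)[C@@H](OC(=O)CCl)[C@@H]1O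
F5 | step 7 | (1R,2R,6R)-6-{(3S)-4-[(2R)-3,3-dimethyloxiran-2-yl]-3-hydroxybut-1-en-2-yl}-3-methylcyclohex-3-ene-1,2-diol | C=C([C@H](C[C@H]1OC1(C)C)O)[C@H]1CC=C(C)[C@@H](O)[C@@H]1O
F6 | step 9 | ring C3,C4-epoxide of 14 with free C1–OH | C=C([C@H](C[C@H]1OC1(C)C)OC(=O)/C(C)=C\C)[C@H]1C[C@@H]2O[C@]2(C)[C@@H](OC(=O)/C(C)=C\C)[C@@H]1O
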